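## Retrosynthetic overview

1. Target 17 is a hydroquinone ring (C1′–C6′) carrying at C1′ the 1,1-disubstituted alkene C2(=C1H2); its neighbour C3 is the only stereocentre (S, O-angeloyl) and bears the prenyl arm C4H2–C5H=C6Me2. No ring is closed anywhere: the benzene ring is bought and only re-oxidised.
2. The C5′–OH is added last (phenol 15 → p-quinone 16 → hydroquinone 17), so this oxygen never needs a protecting group.
3. Key disconnection C2–C3: a lithiation–borylation (1,2-metallate rearrangement) joins the (R)-α-lithiated homoprenyl carbamate (C3–C7) to the α-arylvinyl boronate 5 (C1, C2, ring) and sets C3; oxidation in the same flask gives (S)-allylic alcohol 11. This avoids the labile β,γ-unsaturated aldehyde (4-methylpent-3-enal) that a carbonyl addition at C3 would need.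
4. Boronate 5 comes from aryl alkyne 4, salicylaldehyde 2 and 2-methoxy-3-methylphenol 1, whose single free ortho carbon fixes where the side chain sits.
5. The angelate is put on 11 by mixed-anhydride acylation before the phenol is unmasked.

Key step: step 6

Remark: 1, 6, 12 and (+)-sparteine are taken as purchasable; locants are C1–C7 for the hepta-1,5-diene chain and C1′–C6′ for the ring (C2′ OH, C3′ OMe, C4′ Me, C5′ OH), and C3 is (S) because O > C2 > C4 > H.

## Route

Step 1
Reactants: 1 2-methoxy-3-methylphenol
Product: 2 2-hydroxy-3-methoxy-4-methylbenzaldehyde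
Conditions: MgCl2, Et3N, (CH2O)n, MeCN, reflux; aq HCl work-up
Reagents that add atoms: paraformaldehyde (as formaldehyde), C=O
Why: Magnesium-phenoxide-directed ortho-formylation (Casnati–Skattebøl) delivers formaldehyde through a chelate only to an ortho carbon, and 1 has a single free ortho position (the other carries OMe), so the formyl group must enter para to the methyl group.

Step 2
Reactants: 2 2-hydroxy-3-methoxy-4-methylbenzaldehyde
Product: 3 3-methoxy-2-(methoxymethoxy)-4-methylbenzaldehyde
Conditions: MOMCl, i-Pr2NEt, CH2Cl2, 0 °C → rt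
Reagents that add atoms: chloromethyl methyl ether (MOMCl), COCCl
Why: O-Alkylation of the phenol gives an acetal that should tolerate the basic, organometallic and oxidative steps 3–7 and is small enough not to shield boron in step 6.

Step 3
Reactants: 3 3-methoxy-2-(methoxymethoxy)-4-methylbenzaldehyde
Product: 4 1-ethynyl-3-methoxy-2-(methoxymethoxy)-4-methylbenzene
Conditions: dimethyl (1-diazo-2-oxopropyl)phosphonate, K2CO3, MeOH, rt
Reagents that add atoms: dimethyl (1-diazo-2-oxopropyl)phosphonate (Ohira–Bestmann reagent), COP(=O)(OC)C(=[N+]=[N-])C(C)=O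
Why: Seyferth–Gilbert homologation in the Ohira–Bestmann variant: the diazomethylphosphonate anion formed in situ adds to the aldehyde, and the resulting diazoalkene loses N2 and rearranges to the terminal alkyne under conditions that leave MOM and aryl ethers alone.

Step 4
Reactants: 4 1-ethynyl-3-methoxy-2-(methoxymethoxy)-4-methylbenzene
Product: 5 2-{1-[3-methoxy-2-(methoxymethoxy)-4-methylphenyl]ethenyl}-4,4,5,5-tetramethyl-1,3,2-dioxaborolane
Conditions: B2pin2, SIMes·CuCl (5 mol %), NaOt-Bu (5 mol %), MeOH, THF, −15 → 22 °C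
Reagents that add atoms: bis(pinacolato)diboron, CC1(C)OB(OC1(C)C)B1OC(C)(C)C(C)(C)O1
Why: Cu-catalysed protoboration of a terminal aryl alkyne: with an N-aryl NHC ligand the Cu–Bpin species should add syn with boron on the aryl-bearing (α) carbon, and MeOH protonates the C–Cu bond to give the 1,1-disubstituted vinyl boronate.

Step 5
Reactants: 6 4-methylpent-3-en-1-ol
Product: 7 4-methylpent-3-en-1-yl N,N-diisopropylcarbamate
Conditions: i-Pr2NC(O)Cl, Et3N, CH2Cl2, reflux
Reagents that add atoms: N,N-diisopropylcarbamoyl chloride, CC(C)N(C(C)C)C(Cl)=O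
Why: O-Carbamoylation of a primary alcohol installs the Hoppe directing and leaving group that step 6 needs.

Step 6
Reactants: 7 4-methylpent-3-en-1-yl N,N-diisopropylcarbamate; 5 2-{1-[3-methoxy-2-(methoxymethoxy)-4-methylphenyl]ethenyl}-4,4,5,5-tetramethyl-1,3,2-dioxaborolane
Product: 11 (S)-2-[3-methoxy-2-(methoxymethoxy)-4-methylphenyl]-6-methylhepta-1,5-dien-3-ol, via (R)-lithiated carbamate 8 (not isolated), via lithium boronate complex 9 (not isolated), via (S)-allylic pinacol boronate 10 (not isolated)
Conditions: s-BuLi, (+)-sparteine, Et2O, −78 °C; then 5, −78 °C; MgBr2·OEt2, −78 °C → reflux; then NaOH aq, H2O2, THF, 0 °C → rt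
Reagents that add atoms: hydrogen peroxide, OO
Why: s-BuLi/(+)-sparteine removes the pro-R proton of the OCH2 group of 7 (Hoppe deprotonation; the carbamate C=O directs and stabilises the configurationally stable lithio species 8), and 8 captures the boron of 5 with retention to give boronate complex 9. On warming with MgBr2 the α-arylvinyl group undergoes a stereospecific 1,2-metallate shift anti-periplanar to the departing carbamate (inversion at C3), forming the C2–C3 bond and the (S)-allylic boronate 10; H2O2/NaOH then replaces boron by OH with retention (a 1,2-shift from B to O, no allylic transposition) to give (S)-11. The closest known reaction type is the Hoppe–Aggarwal lithiation–borylation–oxidation of primary alkyl carbamates with alkenyl pinacol boronates, which gives α-substituted allylic boronates and, after oxidation, secondary allylic alcohols. No ring is closed. The single stereocentre C3 is set by the chiral diamine alone (reagent control; (+)-sparteine is required because the α-arylvinyl group outranks the C4 methylene, so the (R)-lithio compound leads to the (S)-alcohol). The step needs α-O-lithiation in preference to deprotonation at the allylic C4–H2 (secured by complex-induced proximity to the carbamate at −78 °C) and migration of the vinyl group rather than a pinacol oxygen (secured by the high migratory aptitude of sp2 carbon and MgBr2 activation of the leaving group).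

Step 7
Reactants: 11 (S)-2-[3-methoxy-2-(methoxymethoxy)-4-methylphenyl]-6-methylhepta-1,5-dien-3-ol; 12 angelic acid [(Z)-2-methylbut-2-enoic acid]
Product: 14 (S)-2-[3-methoxy-2-(methoxymethoxy)-4-methylphenyl]-6-methylhepta-1,5-dien-3-yl (Z)-2-methylbut-2-enoate, via angelic 2,4,6-trichlorobenzoic anhydride 13 (not isolated)
Conditions: 12, 2,4,6-Cl3C6H2COCl, Et3N, toluene, rt; then 11, toluene, 80 °C
Reagents that add atoms: none
Why: Yamaguchi-type mixed-anhydride esterification run without DMAP: the alcohol should attack the less hindered angeloyl carbonyl of 13, the C3–O bond is not touched (retention), and leaving out acyl chloride and nucleophilic catalyst should suppress Z→E isomerisation to the tiglate.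

Step 8
Reactants: 14 (S)-2-[3-methoxy-2-(methoxymethoxy)-4-methylphenyl]-6-methylhepta-1,5-dien-3-yl (Z)-2-methylbut-2-enoate
Product: 15 (S)-2-(2-hydroxy-3-methoxy-4-methylphenyl)-6-methylhepta-1,5-dien-3-yl (Z)-2-methylbut-2-enoate
Conditions: ZnBr2, n-PrSH, CH2Cl2, 0 °C, short reaction time
Reagents that add atoms: none
Why: Lewis-acid-assisted acetal cleavage: ZnBr2 activates the aryl MOM acetal and the thiol traps the methoxymethyl cation within minutes at 0 °C, which should be mild and brief enough to spare the allylic angelate and both alkenes.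

Step 9
Reactants: 15 (S)-2-(2-hydroxy-3-methoxy-4-methylphenyl)-6-methylhepta-1,5-dien-3-yl (Z)-2-methylbut-2-enoate
Product: 16 (S)-2-(5-methoxy-4-methyl-3,6-dioxocyclohexa-1,4-dien-1-yl)-6-methylhepta-1,5-dien-3-yl (Z)-2-methylbut-2-enoate
Conditions: Fremy's salt [(KO3S)2NO], KH2PO4 aq, acetone/H2O, 0 °C → rt
Reagents that add atoms: potassium nitrosodisulfonate (Fremy's salt), [K+].[K+].[O]N(S(=O)(=O)[O-])S(=O)(=O)[O-]
Why: Teuber oxidation: the phenoxyl radical couples with a second nitrosodisulfonate at the free para carbon C5′ and loses imidodisulfonate to give the p-quinone, with isolated alkenes and the ester inert to this radical oxidant.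

Step 10
Reactants: 16 (S)-2-(5-methoxy-4-methyl-3,6-dioxocyclohexa-1,4-dien-1-yl)-6-methylhepta-1,5-dien-3-yl (Z)-2-methylbut-2-enoate
Product: 17 (S)-2-(2,5-dihydroxy-3-methoxy-4-methylphenyl)-6-methylhepta-1,5-dien-3-yl (Z)-2-methylbut-2-enoate
Conditions: Na2S2O4 aq, EtOAc, rt, under Ar; degassed work-up
Reagents that add atoms: none
Why: Two-electron, two-proton reduction of the quinone by dithionite in a two-phase system gives the hydroquinone under near-neutral conditions that should leave the angelate, both alkenes and C3 unchanged.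

## Compound list

1 | 2-methoxy-3-methylphenol | COc1c(C)cccc1O | starting material
2 | 2-hydroxy-3-methoxy-4-methylbenzaldehyde | COc1c(C)ccc(C=O)c1O | intermediate
3 | 3-methoxy-2-(methoxymethoxy)-4-methylbenzaldehyde | COCOc1c(C=O)ccc(C)c1OC | intermediate
4 | 1-ethynyl-3-methoxy-2-(methoxymethoxy)-4-methylbenzene | C#Cc1ccc(C)c(OC)c1OCOC | intermediate
5 | 2-{1-[3-methoxy-2-(methoxymethoxy)-4-methylphenyl]ethenyl}-4,4,5,5-tetramethyl-1,3,2-dioxaborolane | C=C(B1OC(C)(C)C(C)(C)O1)c1ccc(C)c(OC)c1OCOC | intermediate
6 | 4-methylpent-3-en-1-ol | CC(C)=CCCO | starting material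
7 | 4-methylpent-3-en-1-yl N,N-diisopropylcarbamate | CC(C)=CCCOC(=O)N(C(C)C)C(C)C | intermediate
8 | (R)-1-lithio-4-methylpent-3-en-1-yl N,N-diisopropylcarbamate, as its (+)-sparteine complex | [Li][C@H](CC=C(C)C)OC(=O)N(C(C)C)C(C)C | intermediate (not isolated)
9 | lithium [(1R)-1-(N,N-diisopropylcarbamoyloxy)-4-methylpent-3-en-1-yl]{1-[3-methoxy-2-(methoxymethoxy)-4-methylphenyl]ethenyl}(pinacolato)borate | C=C(c1ccc(C)c(OC)c1OCOC)[B-]1(OC(C)(C)C(C)(C)O1)[C@H](CC=C(C)C)OC(=O)N(C(C)C)C(C)C.[Li+] | intermediate (not isolated)
10 | 2-{(3S)-2-[3-methoxy-2-(methoxymethoxy)-4-methylphenyl]-6-methylhepta-1,5-dien-3-yl}-4,4,5,5-tetramethyl-1,3,2-dioxaborolane | C=C(c1ccc(C)c(OC)c1OCOC)[C@H](CC=C(C)C)B1OC(C)(C)C(C)(C)O1 | intermediate (not isolated)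
11 | (S)-2-[3-methoxy-2-(methoxymethoxy)-4-methylphenyl]-6-methylhepta-1,5-dien-3-ol | C=C(c1ccc(C)c(OC)c1OCOC)[C@H](CC=C(C)C)O | intermediate
12 | angelic acid, (Z)-2-methylbut-2-enoic acid | C/C=C(/C)C(=O)O | starting material
13 | (Z)-2-methylbut-2-enoic 2,4,6-trichlorobenzoic anhydride | C/C=C(/C)C(=O)OC(=O)c1c(Cl)cc(Cl)cc1Cl | intermediate (not isolated)
14 | (S)-2-[3-methoxy-2-(methoxymethoxy)-4-methylphenyl]-6-methylhepta-1,5-dien-3-yl (Z)-2-methylbut-2-enoate | C=C(c1ccc(C)c(OC)c1OCOC)[C@H](CC=C(C)C)OC(=O)/C(C)=C\C | intermediate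
15 | (S)-2-(2-hydroxy-3-methoxy-4-methylphenyl)-6-methylhepta-1,5-dien-3-yl (Z)-2-methylbut-2-enoate | C=C(c1ccc(C)c(OC)c1O)[C@H](CC=C(C)C)OC(=O)/C(C)=C\C | intermediate
16 | (S)-2-(5-methoxy-4-methyl-3,6-dioxocyclohexa-1,4-dien-1-yl)-6-methylhepta-1,5-dien-3-yl (Z)-2-methylbut-2-enoate | C=C(C1=CC(=O)C(C)=C(OC)C1=O)[C@H](CC=C(C)C)OC(=O)/C(C)=C\C | intermediate
17 | (S)-2-(2,5-dihydroxy-3-methoxy-4-methylphenyl)-6-methylhepta-1,5-dien-3-yl (Z)-2-methylbut-2-enoate (CNP0248710.1) | C=C(c1cc(O)c(C)c(OC)c1O)[C@H](CC=C(C)C)OC(=O)/C(C)=C\C | target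

## Step count and risks

Total steps: 10. Longest linear sequence: 9 (steps 1–4, then 6–10); step 5 is the one-step side branch.

**Step 6 (key step).** What may go wrong: slow or reversible capture of the lithiated carbamate by the hindered α-arylvinyl boronate, competing deprotonation at the allylic C4–H2 of 7 followed by loss of the carbamate, or erosion of enantiomeric purity before the 1,2-shift. Fallback, setting out from 5 and 6 and coming back at 11: the C2–C3 bond would be made by a catalytic asymmetric Nozaki–Hiyama–Kishi coupling instead. Iododeboronation of 5 (I2, NaOH aq, THF, 0 °C) would give 1-(1-iodoethenyl)-3-methoxy-2-(methoxymethoxy)-4-methylbenzene F1. Buffered Dess–Martin oxidation of 6 (NaHCO3, CH2Cl2, 0 °C) would give 4-methylpent-3-enal F2, used at once without purification. Ni/Cr-mediated coupling of F1 with F2 (CrCl2 cat., NiCl2 complex cat., chiral oxazoline–sulfonamide ligand, Mn, Cp2ZrCl2, MeCN, rt), with the ligand enantiomer chosen for the (S)-carbinol, would return to 11 under neutral conditions that the labile aldehyde should tolerate.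

**Step 7.** What may go wrong: isomerisation of the angeloyl unit to the tigloyl unit during activation or heating, or sluggish acylation of the hindered allylic alcohol. Fallback, setting out from 11 and coming back at 14: the Z-alkene would be built on the ester instead of being carried through an acyl transfer. Esterification of 11 with 2-[bis(2,2,2-trifluoroethoxy)phosphoryl]propanoic acid (DCC, DMAP, CH2Cl2) would give (S)-2-[3-methoxy-2-(methoxymethoxy)-4-methylphenyl]-6-methylhepta-1,5-dien-3-yl 2-[bis(2,2,2-trifluoroethoxy)phosphoryl]propanoate F3. Still–Gennari olefination of F3 with acetaldehyde (KHMDS, 18-crown-6, THF, −78 °C) should give the (Z)-2-methylbut-2-enoate 14.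

**Step 8.** What may go wrong: Lewis-acid ionisation of the allylic angelate with capture of the allyl cation by the freed ortho-phenol (benzofuran formation), or acyl shift from the C3 oxygen to the phenol oxygen. Fallback, setting out from 11 and coming back at 15: the acetal would be removed before any allylic ester is present. Treatment of 11 with ZnBr2/n-PrSH (CH2Cl2, 0 °C) would give (S)-2-(2-hydroxy-3-methoxy-4-methylphenyl)-6-methylhepta-1,5-dien-3-ol F4. Acylation of both hydroxyl groups of F4 with excess anhydride 13 (Et3N, toluene, 80 °C) would give the bis-angelate (S)-2-{3-methoxy-4-methyl-2-[(Z)-2-methylbut-2-enoyloxy]phenyl}-6-methylhepta-1,5-dien-3-yl (Z)-2-methylbut-2-enoate F5. Selective ammonolysis of the much more reactive aryl ester of F5 (NH3, MeOH, 0 °C) should give phenol 15.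

## Further compounds

F1 | step 6 | 1-(1-iodoethenyl)-3-methoxy-2-(methoxymethoxy)-4-methylbenzene | C=C(I)c1ccc(C)c(OC)c1OCOC
F2 | step 6 | 4-methylpent-3-enal | CC(C)=CCC=O
F3 | step 7 | (S)-2-[3-methoxy-2-(methoxymethoxy)-4-methylphenyl]-6-methylhepta-1,5-dien-3-yl 2-[bis(2,2,2-trifluoroethoxy)phosphoryl]propanoate | C=C(c1ccc(C)c(OC)c1OCOC)[C@H](CC=C(C)C)OC(=O)C(C)P(=O)(OCC(F)(F)F)OCC(F)(F)F
F4 | step 8 | (S)-2-(2-hydroxy-3-methoxy-4-methylphenyl)-6-methylhepta-1,5-dien-3-ol | C=C(c1ccc(C)c(OC)c1O)[C@H](CC=C(C)C)O
F5 | step 8 | (S)-2-{3-methoxy-4-methyl-2-[(Z)-2-methylbut-2-enoyloxy]phenyl}-6-methylhepta-1,5-dien-3-yl (Z)-2-methylbut-2-enoate | C=C(c1ccc(C)c(OC)c1OC(=O)/C(C)=C\C)[C@H](CC=C(C)C)OC(=O)/C(C)=C\C
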